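The route rests on closing the seven-membered ring E (C8–C9=C10–C11–C12–C6–C5, Daphniphyllum numbering, C1 = lactam carbonyl) last, at the C10–C11 bond, by hydroboration of a C6 vinyl group and intramolecular B-alkyl Suzuki–Miyaura coupling with a C10 enol triflate. The step exploits that C10 is an sp2 carbon of the cyclopentene (ring D) and that C9 on C8 and C12 on C6 are cis-1,3 on the δ-lactam (ring A), so C11 lies next to C10. The precursor is a tetracycle: the bridged lactam with the nine-membered ring B (closed by Mitsunobu N-alkylation of a nosylamide) spiro-fused at C8 to the bicyclo[3.3.0]octene (rings C and D).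

Key step: step 20

Remarks on the chemistry:
- Numbering: N; C1 lactam C=O; C2 carbinol carbon; C5, C8 quaternary; C7, C19 the N–CH2 groups; C14 bears CO2Me; C18 bears CH3; C21 is the CH2O carbon. Rings: A = N/C1/C8/C5/C6/C7; B = N/C19/C18/C2/C3/C4/C5/C6/C7; C = C8/C13/C14/C15/C9; D = C9/C10/C17/C16/C15; E = C5/C6/C12/C11/C10/C9/C8.
- Assumption: 1, 2, 4, 6, 9, 20, 23 and all reagents are taken as commercially available; 21 is made fresh (step 13) because it does not keep.

Step 1
Reactants: 1 tert-butyl 2-oxo-2,5-dihydro-1H-pyrrole-1-carboxylate; 2 potassium vinyltrifluoroborate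
Product: 3 tert-butyl (4R)-4-ethenyl-2-oxopyrrolidine-1-carboxylate
Conditions: [Rh(cod)2]BF4 (3 mol %), (R)-BINAP, toluene/H2O, 80 °C
Reagents that add atoms: none
Why: Rhodium-catalysed asymmetric conjugate addition of an alkenylboron reagent to the unsaturated lactam should set C6, the ligand enantiomer being the one that delivers vinyl to the face giving the (R)-lactam.

Step 2
Reactants: 3 tert-butyl (4R)-4-ethenyl-2-oxopyrrolidine-1-carboxylate; 4 2-(2-bromoethyl)-1,3-dioxolane
Product: 5 trans-3-[2-(1,3-dioxolan-2-yl)ethyl]-4-ethenyl N-Boc-pyrrolidinone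
Conditions: LiN(i-Pr)2, THF, −78 °C; then 4, DMPU, −78 → −20 °C
Reagents that add atoms: none
Why: Lactam enolate alkylation, the electrophile entering trans to the adjacent vinyl group (this centre is enolised again in step 3).

Step 3
Reactants: 5 trans-3-[2-(1,3-dioxolan-2-yl)ethyl]-4-ethenyl N-Boc-pyrrolidinone; 6 tert-butyl bromoacetate
Product: 7 3,3-dialkylated N-Boc-pyrrolidinone (quaternary C5)
Conditions: LiN(SiMe3)2, THF, −78 °C; then 6, −78 → −40 °C
Reagents that add atoms: none
Why: Alkylation of the tetrasubstituted lactam enolate anti to the C6 vinyl group should set quaternary C5 with the acetate arm (C8–C1) trans and the C4 chain cis to vinyl.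

Step 4
Reactants: 7 3,3-dialkylated N-Boc-pyrrolidinone
Product: 8 C2 aldehyde
Conditions: PPTS, acetone/H2O, 50 °C
Reagents that add atoms: water, O
Why: Acid-catalysed acetal hydrolysis unmasks the aldehyde under conditions that the Boc-lactam and the tert-butyl ester should survive.

Step 5
Reactants: 8 C2 aldehyde; 9 (S)-4-benzyl-3-propanoyloxazolidin-2-one
Product: 10 syn-aldol adduct
Conditions: 9, Bu2BOTf, i-Pr2NEt, CH2Cl2, −78 → 0 °C; then 8, −78 → 0 °C; pH 7 buffer/MeOH work-up
Reagents that add atoms: none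
Why: Evans syn-aldol reaction through the Z-boron enolate and a chair transition state; the auxiliary should set C2 (R, hydroxyl) and C18 (methyl) in the syn relationship of the target.

Step 6
Reactants: 10 syn-aldol adduct
Product: 11 C2 triisopropylsilyl ether
Conditions: TIPSOTf, 2,6-lutidine, CH2Cl2, 0 °C
Reagents that add atoms: triisopropylsilyl trifluoromethanesulfonate, CC(C)[Si](C(C)C)(C(C)C)OS(=O)(=O)C(F)(F)F
Why: Silylation of the hindered secondary alcohol with a silyl triflate.

Step 7
Reactants: 11 C2 triisopropylsilyl ether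
Product: 12 Boc-amino diol tert-butyl ester
Conditions: LiBH4, MeOH (1 equiv), THF, 0 °C → rt
Reagents that add atoms: none
Why: Borohydride reduction cleaves the N-acyl oxazolidinone to the C19 alcohol and opens the N-Boc lactam to the C21 alcohol and the C7 carbamate, leaving the tert-butyl ester.

Step 8
Reactants: 12 Boc-amino diol tert-butyl ester
Product: 14 nosylamide lactone alcohol, via ammonium lactone trifluoroacetate 13 (not isolated)
Conditions: CF3CO2H/CH2Cl2, 0 °C → rt; evaporate; then 2-nitrobenzenesulfonyl chloride, Et3N, CH2Cl2, 0 °C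
Reagents that add atoms: 2-nitrobenzenesulfonyl chloride, O=[N+]([O-])c1ccccc1S(Cl)(=O)=O; trifluoroacetic acid, OC(=O)C(F)(F)F (counter-ion of 13 only)
Why: Acidolysis removes Boc and the tert-butyl ester, the acid lactonises onto the C21 hydroxyl (γ-lactone), and the amine is then sulfonylated faster than the primary C19 alcohol.

Step 9
Reactants: 14 nosylamide lactone alcohol
Product: 15 N-nosyl azonane spiro-lactone
Conditions: PPh3, DIAD, toluene (0.005 M), 0 °C → rt
Reagents that add atoms: none
Why: Intramolecular Mitsunobu N-alkylation of the acidic nosylamide by the primary C19 alcohol, a method established for eight- to ten-membered cyclic amines, should close ring B.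

Step 10
Reactants: 15 N-nosyl azonane spiro-lactone
Product: 17 bridged lactam alcohol, via azonane amine 16 (not isolated)
Conditions: PhSH, K2CO3, DMF, rt; then 70 °C
Reagents that add atoms: none
Why: Thiolate SNAr removes the nosyl group and the secondary amine opens the γ-lactone across the ring to give the six-membered lactam (ring A), freeing the C21 alcohol.

Step 11
Reactants: 17 bridged lactam alcohol
Product: 18 C21 tert-butyldimethylsilyl ether
Conditions: TBSCl, imidazole, DMF, rt
Reagents that add atoms: tert-butyldimethylsilyl chloride, CC(C)(C)[Si](C)(C)Cl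
Why: Standard silylation of the primary alcohol ahead of strong-base chemistry.

Step 12
Reactants: 18 C21 tert-butyldimethylsilyl ether
Product: 19 C8-chloroacetyl lactam
Conditions: LiN(i-Pr)2 (2.2 equiv), THF, −78 °C; then ClCH2C(O)N(OMe)Me, −78 → −40 °C; AcOH quench
Reagents that add atoms: 2-chloro-N-methoxy-N-methylacetamide, CON(C)C(=O)CCl
Why: Claisen-type C-acylation of the lactam enolate by a Weinreb amide installs C9 and C15 and acidifies C8–H; the C8 configuration is not yet fixed.

Step 13
Reactants: 20 dimethyl malonate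
Product: 21 dimethyl methylenemalonate
Conditions: paraformaldehyde, Cu(OAc)2 (cat.), KOAc (cat.), AcOH, 90 °C; distilled before use
Reagents that add atoms: formaldehyde (as paraformaldehyde), C=O
Why: Knoevenagel condensation gives the doubly activated acceptor.

Step 14
Reactants: 19 C8-chloroacetyl lactam; 21 dimethyl methylenemalonate
Product: 22 spiro cyclopentanone gem-diester (rings A, B, C)
Conditions: Cs2CO3, MeCN, 0 °C, slow addition of 21
Reagents that add atoms: none
Why: Michael-initiated ring closure: the β-keto lactam enolate adds to the methylenemalonate and the malonate anion displaces the α-keto chloride (5-exo-tet); C13 should enter C8 on the face anti to the vinyl-bearing C6, leaving C9 cis to C12.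

Step 15
Reactants: 22 spiro cyclopentanone gem-diester; 23 propargyl bromide
Product: 24 C15-propargyl ketone
Conditions: LiN(SiMe3)2, THF, −78 °C; then 23, −78 → 0 °C
Reagents that add atoms: none
Why: Alkylation of the only possible ketone enolate (C15) with a reactive propargylic halide; the C15 configuration is irrelevant because C15 becomes sp2 in step 18.

Step 16
Reactants: 24 C15-propargyl ketone
Product: 25 keto aldehyde
Conditions: CpRuCl(dppm) (5 mol %), i-PrOH/H2O, 90 °C
Reagents that add atoms: water, O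
Why: Ruthenium-catalysed anti-Markovnikov hydration of the terminal alkyne through a vinylidene should give the C10 aldehyde and leave the alkene untouched.

Step 17
Reactants: 25 keto aldehyde
Product: 26 cis-fused α-ketol (rings A–D)
Conditions: 3-benzyl-5-(2-hydroxyethyl)-4-methylthiazolium chloride (20 mol %), Et3N, t-BuOH, 50 °C
Reagents that add atoms: none
Why: Carbene-catalysed intramolecular crossed benzoin reaction: the acyl anion equivalent from the aldehyde adds to the C9 ketone (5-exo-trig), closing ring D.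

Step 18
Reactants: 26 cis-fused α-ketol
Product: 27 ring-fusion enone
Conditions: Burgess reagent, toluene, 70 °C
Reagents that add atoms: none
Why: syn-Elimination of the tertiary alcohol toward its only β-hydrogen (C15–H) gives the conjugated C9=C15 enone.

Step 19
Reactants: 27 ring-fusion enone
Product: 29 C10 enol triflate, via silyl enol ether 28 (not isolated)
Conditions: Cu(OAc)2·H2O (5 mol %), 1,2-bis(diphenylphosphino)benzene, (EtO)2MeSiH, toluene, rt; then CsF, PhNTf2, DME, rt
Reagents that add atoms: N-phenylbis(trifluoromethanesulfonimide), O=S(=O)(N(c1ccccc1)S(=O)(=O)C(F)(F)F)C(F)(F)F; diethoxymethylsilane, CCO[SiH](C)OCC (in 28 only)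
Why: Copper hydride 1,4-hydrosilylation should deliver hydride to C15 from the face of the C1 carbonyl, away from the bulky C5 arm of the spiro centre, and gives the C9=C10 enol silane regiospecifically, which fluoride converts into the triflate.

Step 20
Reactants: 29 C10 enol triflate
Product: 31 pentacyclic gem-diester, via alkylborane 30 (not isolated)
Conditions: 9-BBN-H (2 equiv), THF, rt; then Pd(dppf)Cl2 (20 mol %), AsPh3, Cs2CO3, H2O, DMF/THF, 50 °C, 0.003 M
Reagents that add atoms: 9-borabicyclo[3.3.1]nonane, B1C2CCCC1CCC2 (in 30 only)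
Why: Anti-Markovnikov hydroboration of the only monosubstituted alkene (C12=C11) gives the C11 alkylborane 30; oxidative addition of zerovalent palladium into the C10–OTf bond, base-assisted boron-to-palladium alkyl transfer and reductive elimination then forge C10–C11. The closest known reaction type is the intramolecular B-alkyl Suzuki–Miyaura cyclisation of alkenyl triflates and halides used for medium and large carbocycles. Ring E closes by sp2–sp3 reductive elimination from an eight-membered palladacycle, the C9=C10 double bond ending endocyclic to rings D and E. No stereocentre is created, and C6, C8 and C15 are not touched. The step needs chemoselective hydroboration (the tetrasubstituted enol triflate alkene, the esters and the lactam should be inert to 9-BBN-H at room temperature) and cyclisation ahead of intermolecular coupling or protodeboronation; the cis-1,3 relationship of C9 and C12 on ring A, which holds C11 beside C10, and high dilution should secure this.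

Step 21
Reactants: 31 pentacyclic gem-diester
Product: 32 C14 mono-ester
Conditions: LiCl, H2O, DMSO, 150 °C
Reagents that add atoms: none
Why: Krapcho dealkoxycarbonylation; the ester enolate released on decarboxylation should be protonated on the open face syn to C1, leaving CO2Me cis to C5 (kinetic control of C14).

Step 22
Reactants: 32 C14 mono-ester
Product: 33 C2,C21-diol
Conditions: HF·pyridine, THF/pyridine, 0 → 40 °C
Reagents that add atoms: none
Why: Fluoride cleavage of both silyl ethers under conditions that leave the methyl ester and the lactam alone.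

Step 23
Reactants: 33 C2,C21-diol
Product: 34 target
Conditions: Ac2O (1.1 equiv), pyridine, CH2Cl2, 0 °C
Reagents that add atoms: acetic anhydride, CC(=O)OC(C)=O
Why: Selective acylation of the primary C21 alcohol over the hindered secondary C2 alcohol.

Compound list
1 | tert-butyl 2-oxo-2,5-dihydro-1H-pyrrole-1-carboxylate | CC(C)(C)OC(=O)N1CC=CC1=O | starting material
2 | potassium vinyltrifluoroborate | [K+].C=C[B-](F)(F)F | starting material
3 | tert-butyl (4R)-4-ethenyl-2-oxopyrrolidine-1-carboxylate | CC(C)(C)OC(=O)N1C[C@@H](C=C)CC1=O | intermediate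
4 | 2-(2-bromoethyl)-1,3-dioxolane | BrCCC1OCCO1 | starting material
5 | tert-butyl 3-[2-(1,3-dioxolan-2-yl)ethyl]-4-ethenyl-2-oxopyrrolidine-1-carboxylate, 3,4-trans | CC(C)(C)OC(=O)N1C[C@@H](C=C)[C@H](CCC2OCCO2)C1=O | intermediate
6 | tert-butyl bromoacetate | CC(C)(C)OC(=O)CBr | starting material
7 | tert-butyl 3-(2-tert-butoxy-2-oxoethyl)-3-[2-(1,3-dioxolan-2-yl)ethyl]-4-ethenyl-2-oxopyrrolidine-1-carboxylate, acetate arm trans to vinyl | CC(C)(C)OC(=O)N1C[C@@H](C=C)[C@@](CC(=O)OC(C)(C)C)(CCC2OCCO2)C1=O | intermediate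
8 | the 3-(3-oxopropyl) aldehyde from 7 | CC(C)(C)OC(=O)N1C[C@@H](C=C)[C@@](CC(=O)OC(C)(C)C)(CCC=O)C1=O | intermediate
9 | (S)-4-benzyl-3-propanoyloxazolidin-2-one | CCC(=O)N1[C@@H](Cc2ccccc2)COC1=O | starting material
10 | syn-aldol adduct, (2S,3R)-3-hydroxy-2-methylacyl oxazolidinone (C18, C2) | CC(C)(C)OC(=O)N1C[C@@H](C=C)[C@@](CC(=O)OC(C)(C)C)(CC[C@@H](O)[C@H](C)C(=O)N2[C@@H](Cc3ccccc3)COC2=O)C1=O | intermediate
11 | C2 triisopropylsilyl ether of 10 | CC(C)(C)OC(=O)N1C[C@@H](C=C)[C@@](CC(=O)OC(C)(C)C)(CC[C@@H](O[Si](C(C)C)(C(C)C)C(C)C)[C@H](C)C(=O)N2[C@@H](Cc3ccccc3)COC2=O)C1=O | intermediate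
12 | open-chain Boc-amine (C7) with C19 and C21 primary alcohols and C1 tert-butyl ester | CC(C)(C)OC(=O)NC[C@@H](C=C)[C@@](CC(=O)OC(C)(C)C)(CC[C@@H](O[Si](C(C)C)(C(C)C)C(C)C)[C@H](C)CO)CO | intermediate
13 | C7 ammonium trifluoroacetate of the C21–O–C1 γ-lactone | [NH3+]C[C@@H](C=C)[C@]1(CC[C@@H](O[Si](C(C)C)(C(C)C)C(C)C)[C@H](C)CO)CC(=O)OC1.[O-]C(=O)C(F)(F)F | intermediate
14 | C7 2-nitrobenzenesulfonamide of the γ-lactone, C19 alcohol free | O=[N+]([O-])c1ccccc1S(=O)(=O)NC[C@@H](C=C)[C@]2(CC[C@@H](O[Si](C(C)C)(C(C)C)C(C)C)[C@H](C)CO)CC(=O)OC2 | intermediate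
15 | N-nosyl azonane (ring B) spiro-fused at C5 to the γ-lactone | O=[N+]([O-])c1ccccc1S(=O)(=O)N1C[C@@H](C=C)[C@@]2(CC(=O)OC2)CC[C@@H](O[Si](C(C)C)(C(C)C)C(C)C)[C@H](C)C1 | intermediate
16 | free azonane amine spiro-lactone | N1C[C@@H](C=C)[C@@]2(CC(=O)OC2)CC[C@@H](O[Si](C(C)C)(C(C)C)C(C)C)[C@H](C)C1 | intermediate
17 | bridged lactam (rings A and B), C21 alcohol, C6 vinyl, C2 OTIPS | O=C1N2C[C@@H](C=C)[C@](C1)(CO)CC[C@@H](O[Si](C(C)C)(C(C)C)C(C)C)[C@H](C)C2 | intermediate
18 | C21 tert-butyldimethylsilyl ether of 17 | O=C1N2C[C@@H](C=C)[C@](C1)(CO[Si](C)(C)C(C)(C)C)CC[C@@H](O[Si](C(C)C)(C(C)C)C(C)C)[C@H](C)C2 | intermediate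
19 | C8-chloroacetyl lactam (C8 epimers, enolisable) | O=C1N2C[C@@H](C=C)[C@](C1C(=O)CCl)(CO[Si](C)(C)C(C)(C)C)CC[C@@H](O[Si](C(C)C)(C(C)C)C(C)C)[C@H](C)C2 | intermediate
20 | dimethyl malonate | COC(=O)CC(=O)OC | starting material
21 | dimethyl methylenemalonate | COC(=O)C(=C)C(=O)OC | intermediate
22 | spiro cyclopentanone: C9 ketone, C14 gem-dimethyl ester, C9 cis to C12 on ring A | COC(=O)C1(C(=O)OC)C[C@]2(C(=O)C1)C(=O)N3C[C@@H](C=C)[C@]2(CO[Si](C)(C)C(C)(C)C)CC[C@@H](O[Si](C(C)C)(C(C)C)C(C)C)[C@H](C)C3 | intermediate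
23 | propargyl bromide | C#CCBr | starting material
24 | C15-propargyl ketone (C15 epimers) | COC(=O)C1(C(=O)OC)C[C@]2(C(=O)C1CC#C)C(=O)N3C[C@@H](C=C)[C@]2(CO[Si](C)(C)C(C)(C)C)CC[C@@H](O[Si](C(C)C)(C(C)C)C(C)C)[C@H](C)C3 | intermediate
25 | keto aldehyde, C15–CH2CH2CHO (C15 epimers) | COC(=O)C1(C(=O)OC)C[C@]2(C(=O)C1CCC=O)C(=O)N3C[C@@H](C=C)[C@]2(CO[Si](C)(C)C(C)(C)C)CC[C@@H](O[Si](C(C)C)(C(C)C)C(C)C)[C@H](C)C3 | intermediate
26 | α-ketol: C9 tertiary alcohol, C10 ketone, rings C/D cis-fused (C9/C15 diastereomers) | COC(=O)C1(C(=O)OC)C[C@]2(C3(O)C(=O)CCC31)C(=O)N4C[C@@H](C=C)[C@]2(CO[Si](C)(C)C(C)(C)C)CC[C@@H](O[Si](C(C)C)(C(C)C)C(C)C)[C@H](C)C4 | intermediate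
27 | enone: C10 ketone, C9=C15 | COC(=O)C1(C(=O)OC)C[C@]2(C3=C1CCC3=O)C(=O)N4C[C@@H](C=C)[C@]2(CO[Si](C)(C)C(C)(C)C)CC[C@@H](O[Si](C(C)C)(C(C)C)C(C)C)[C@H](C)C4 | intermediate
28 | C10 diethoxymethylsilyl enol ether, C9=C10, C15–H cis to C1 | COC(=O)C1(C(=O)OC)C[C@]2(C3=C(O[Si](C)(OCC)OCC)CC[C@@H]31)C(=O)N4C[C@@H](C=C)[C@]2(CO[Si](C)(C)C(C)(C)C)CC[C@@H](O[Si](C(C)C)(C(C)C)C(C)C)[C@H](C)C4 | intermediate
29 | C10 enol triflate, C9=C10, C15–H cis to C1 | COC(=O)C1(C(=O)OC)C[C@]2(C3=C(OS(=O)(=O)C(F)(F)F)CC[C@@H]31)C(=O)N4C[C@@H](C=C)[C@]2(CO[Si](C)(C)C(C)(C)C)CC[C@@H](O[Si](C(C)C)(C(C)C)C(C)C)[C@H](C)C4 | intermediate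
30 | C11 B-alkyl-9-BBN derivative of 29 | COC(=O)C1(C(=O)OC)C[C@]2(C3=C(OS(=O)(=O)C(F)(F)F)CC[C@@H]31)C(=O)N4C[C@@H](CCB5C6CCCC5CCC6)[C@]2(CO[Si](C)(C)C(C)(C)C)CC[C@@H](O[Si](C(C)C)(C(C)C)C(C)C)[C@H](C)C4 | intermediate
31 | pentacycle (rings A–E) with C14 gem-dimethyl ester, C21 OTBS, C2 OTIPS | COC(=O)C1(C(=O)OC)C[C@@]23C(=O)N4C[C@@H](CCC5=C2[C@@H]1CC5)[C@]3(CO[Si](C)(C)C(C)(C)C)CC[C@@H](O[Si](C(C)C)(C(C)C)C(C)C)[C@H](C)C4 | intermediate
32 | C14 mono methyl ester (CO2Me cis to C5), bis-silyl ether | COC(=O)[C@@H]1C[C@@]23C(=O)N4C[C@@H](CCC5=C2[C@@H]1CC5)[C@]3(CO[Si](C)(C)C(C)(C)C)CC[C@@H](O[Si](C(C)C)(C(C)C)C(C)C)[C@H](C)C4 | intermediate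
33 | deacetyl target (C2 and C21 alcohols) | COC(=O)[C@@H]1C[C@@]23C(=O)N4C[C@@H](CCC5=C2[C@@H]1CC5)[C@]3(CO)CC[C@@H](O)[C@H](C)C4 | intermediate
34 | CNP0296366.1 | COC(=O)[C@@H]1C[C@@]23C(=O)N4C[C@@H](CCC5=C2[C@@H]1CC5)[C@]3(COC(C)=O)CC[C@@H](O)[C@H](C)C4 | target

Total step count: 23. Longest linear sequence: 22 steps (steps 1–12 and 14–23; step 13 is a side branch).

Steps most likely to fail

Step 19. Hydride transfer to the fully substituted C15, which is flanked by the quaternary C14, may be too slow, or the hydride may be delivered with poor facial selectivity. The fallback sets out from 27 and comes back at 29. The enone would be reduced by electron transfer with SmI2/HMPA/t-BuOH in THF at −78 °C, which does not depend on steric access of a metal hydride; the β-carbanion should be protonated by the bulky alcohol from the C1 face. The samarium enolate would be trapped with Me3SiCl as the trimethylsilyl enol ether F1, and F1 treated with CsF and PhNTf2 to give 29.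

Step 17. The acyl anion equivalent may fail to add to the hindered C9 ketone, the aldehyde condensing with itself instead. The fallback sets out from 25 and comes back at 26. SmI2-mediated ketyl pinacol cyclisation (THF, t-BuOH, −78 °C) would close ring D as the cis-diol F2, and oxidation of the secondary C10 alcohol (SO3·pyridine, DMSO, i-Pr2NEt) would give 26.

Step 20. Transmetalation or reductive elimination at the tetrasubstituted, neopentyl-flanked triflate may be slower than protodeboronation or triflate reduction. The fallback sets out from 29 and comes back at 31 and moves the ring closure to C11=C12. Stille coupling with tributyl(vinyl)stannane (Pd(PPh3)4, CuI, CsF, DMF) would give the C10-vinyl triene F3. Ring-closing metathesis with the second-generation Grubbs catalyst would give the ring E diene F4. Diimide (2-nitrobenzenesulfonylhydrazide, Et3N) should reduce only the disubstituted C11=C12 alkene to give 31.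

Further compounds
F1 | step 19 | C10 trimethylsilyl enol ether, C9=C10, C15–H cis to C1 | COC(=O)C1(C(=O)OC)C[C@]2(C3=C(O[Si](C)(C)C)CC[C@@H]31)C(=O)N4C[C@@H](C=C)[C@]2(CO[Si](C)(C)C(C)(C)C)CC[C@@H](O[Si](C(C)C)(C(C)C)C(C)C)[C@H](C)C4
F2 | step 17 | C9,C10 cis-diol of rings C/D | COC(=O)C1(C(=O)OC)C[C@]2(C3(O)C(O)CCC31)C(=O)N4C[C@@H](C=C)[C@]2(CO[Si](C)(C)C(C)(C)C)CC[C@@H](O[Si](C(C)C)(C(C)C)C(C)C)[C@H](C)C4
F3 | step 20 | C10-vinyl triene | COC(=O)C1(C(=O)OC)C[C@]2(C3=C(C=C)CC[C@@H]31)C(=O)N4C[C@@H](C=C)[C@]2(CO[Si](C)(C)C(C)(C)C)CC[C@@H](O[Si](C(C)C)(C(C)C)C(C)C)[C@H](C)C4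
F4 | step 20 | pentacyclic C9=C10/C11=C12 diene | COC(=O)C1(C(=O)OC)C[C@@]23C(=O)N4C[C@@H](C=CC5=C2[C@@H]1CC5)[C@]3(CO[Si](C)(C)C(C)(C)C)CC[C@@H](O[Si](C(C)C)(C(C)C)C(C)C)[C@H](C)C4
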